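**Retrosynthetic overview**
1. The strategy rests on rings C and D, a bicyclo[3.2.1]octane whose seven-membered circuit C8–C9–C11–C12–C13–C16–C15 is spanned by C14. It is read as the (4+3) adduct of a cyclopentadiene (ring D: C8, C15, C16, C13, C14) and a C9–C11–C12 allyl cation; C10–C5–C6 of ring B is the tether, and C16 (the carbon of the exocyclic methylene) is the carbonyl carbon of a cyclopentenone.
2. Target ⇒ 17-nor-16-ketone acetonide (Wittig for C17) ⇒ (4+3) cycloadduct ⇒ 2-silyloxycyclopentadiene tethered to a 2-ethoxyallyl pivalate ⇒ C6 enol triflate + 3-stannylcyclopentenone (Stille), and C9 aldehyde + 1-ethoxyvinyllithium.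
3. Ring A ⇒ ester-tethered Diels–Alder reaction of a silyl diene diol with citraconic anhydride (C4, C5, C10; resolution), allylsilane transposition to the 2,3-ene, lactone switch (γ to 19,20-δ) with MeLi, osmylation for C2 and C3.
4. Ring order: A (with γ-lactone) → 19,20-δ-lactone → preformed ring D attached at C6 → rings B and C closed together.

Key step: step 18

Remark: gibberellane atom numbers are used throughout. The enantiomer of the amine in step 5 is chosen so that the less soluble 1-phenylethylammonium salt holds the acid of the configuration shown. The C9 epimers of 25, 26, 30 and 31 are carried together.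

**Step 1**
Reactants: 1 allyltrimethylsilane
Product: 3 (E)-1,3-bis(trimethylsilyl)propene, via [1-(trimethylsilyl)allyl]lithium 2 (not isolated)
Conditions: s-BuLi, TMEDA, THF, −78 °C; Me3SiCl, −78 °C → rt
Reagents that add atoms: chlorotrimethylsilane C[Si](C)(C)Cl
Why: Allylic deprotonation and silylation of the silyl-substituted allyl anion at the carbon remote from silicon (γ-attack) should give the (E)-1,3-disilylpropene.

**Step 2**
Reactants: 3 (E)-1,3-bis(trimethylsilyl)propene; 4 2,2-dimethyl-1,3-dioxan-5-one
Product: 7 2,2-dimethyl-5-[(E)-3-(trimethylsilyl)prop-2-en-1-ylidene]-1,3-dioxane, via [(E)-1,3-bis(trimethylsilyl)allyl]lithium 5 (not isolated), via lithium alkoxide adduct 6 (not isolated)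
Conditions: s-BuLi, TMEDA, THF, −78 → −30 °C; 4, −78 °C → rt; aq NH4Cl
Reagents that add atoms: none
Why: Peterson olefination, in which the symmetrical bis-silylallyl anion adds to the ketone and the β-silyl alkoxide loses Me3SiOLi in the flask; the new alkene carbon carries two like arms, so only the (E)-vinylsilane geometry inherited from the W-shaped anion is at issue.

**Step 3**
Reactants: 7 2,2-dimethyl-5-[(E)-3-(trimethylsilyl)prop-2-en-1-ylidene]-1,3-dioxane
Product: 8 2-[(E)-3-(trimethylsilyl)prop-2-en-1-ylidene]propane-1,3-diol
Conditions: AcOH/H2O/THF, rt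
Reagents that add atoms: none
Why: Acid-catalysed acetal hydrolysis under conditions too mild to protodesilylate the dienylsilane.

**Step 4**
Reactants: 8 2-[(E)-3-(trimethylsilyl)prop-2-en-1-ylidene]propane-1,3-diol; 9 citraconic anhydride
Product: 11 racemic Diels–Alder acid (ring A cyclohex-1-ene with cis-fused γ-lactone from the C6 carbonyl to O–C20; C19 acid and methyl on C4; C9 hydroxymethyl on C10; SiMe3 on C3), via citraconate half-ester 10 (not isolated)
Conditions: DMAP (cat.), toluene, rt; then BHT, o-xylene, 140 °C
Reagents that add atoms: none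
Why: Alcoholysis of the anhydride at the carbonyl remote from the methyl group, then an ester-tethered intramolecular Diels–Alder reaction in which the (Z)-dienophile fixes C4 against C5 and the three-atom tether C20–O–C6 should give the cis-fused lactone and so fix C10; the two geometrical monoesters interconvert by acyl migration and lead to the same relative configuration at C4, C5 and C10, only the immaterial C3 silyl centre being open.

**Step 5**
Reactants: 11 racemic Diels–Alder acid
Product: 12 Diels–Alder acid as the single enantiomer drawn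
Conditions: 1-phenylethylamine (the antipode that furnishes 12 as the less soluble salt), EtOH/EtOAc, fractional crystallisation; then 1 M HCl, EtOAc
Reagents that add atoms: none
Why: Classical resolution through diastereomeric ammonium carboxylate salts makes C4, C5 and C10 absolute (to be confirmed by X-ray analysis of the salt), and the crystallisation should also leave any minor C3 epimer in the mother liquor.

**Step 6**
Reactants: 12 Diels–Alder acid (single enantiomer)
Product: 13 methyl ester of 12
Conditions: Me3SiCHN2, toluene/MeOH, 0 °C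
Reagents that add atoms: trimethylsilyldiazomethane C[Si](C)(C)C=[N+]=[N-]
Why: Esterification by O-alkylation of the carboxylate with a diazoalkane, which avoids attack at the hindered C19 carbonyl on the quaternary C4.

**Step 7**
Reactants: 13 methyl ester of 12
Product: 14 2,3-ene hydroxy ester (C3 silicon removed, C1 now CH2)
Conditions: CF3CO2H, CH2Cl2, 0 °C; then NaHCO3, MeOH/H2O
Reagents that add atoms: none
Why: Protodesilylation of the allylsilane in the SE2' sense: protonation at C1 gives the β-silyl cation and loss of silicon from C3 moves the double bond to C2=C3, while the ester made beforehand cannot lactonise onto the cation.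

**Step 8**
Reactants: 14 2,3-ene hydroxy ester
Product: 15 C9 tert-butyldimethylsilyl ether of 14
Conditions: t-BuMe2SiCl, imidazole, DMF, rt
Reagents that add atoms: tert-butyldimethylsilyl chloride CC(C)(C)[Si](C)(C)Cl
Why: Standard silylation of the primary neopentyl alcohol.

**Step 9**
Reactants: 15 C9 silyl ether with γ-lactone and C19 methyl ester
Product: 17 19,20-δ-lactone with C6 acetyl group (2,3-ene and C9 silyl ether), via lithium keto alkoxide 16 (not isolated)
Conditions: MeLi (1.05 equiv), THF, −78 °C → 0 °C; aq NH4Cl
Reagents that add atoms: methyllithium [Li]C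
Why: Mono-addition of the organolithium to the γ-lactone gives a lactolate that opens on warming to the methyl ketone (C7 introduced), and the freed C20 alkoxide, 1,3-diaxial to C19, attacks the methyl ester in a translactonisation to the six-membered lactone; C5 keeps its configuration with the acetyl group equatorial on ring A.

**Step 10**
Reactants: 17 19,20-δ-lactone methyl ketone
Product: 18 cis-2,3-diol on the face opposite the lactone bridge
Conditions: OsO4 (cat.), N-methylmorpholine N-oxide, acetone/H2O, rt
Reagents that add atoms: osmium tetroxide O=[Os](=O)(=O)=O; N-methylmorpholine N-oxide C[N+]1([O-])CCOCC1; water O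
Why: Catalytic osmium tetroxide cis-dihydroxylation (Upjohn conditions) from the face of C2=C3 opposite to the pseudo-axial C19 of the lactone bridge, which sets C2 and C3 cis to the C18 methyl group.

**Step 11**
Reactants: 18 cis-2,3-diol
Product: 19 2,3-acetonide
Conditions: Me2C(OMe)2, PPTS (cat.), CH2Cl2, rt
Reagents that add atoms: 2,2-dimethoxypropane COC(C)(C)OC
Why: Acid-catalysed acetal exchange gives the cis-fused dioxolane and leaves the silyl ether untouched.

**Step 12**
Reactants: 19 2,3-acetonide methyl ketone
Product: 20 C6 enol triflate (C6=C7 with OTf on C6)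
Conditions: KN(SiMe3)2, THF, −78 °C; PhNTf2, −78 → −30 °C
Reagents that add atoms: N-phenylbis(trifluoromethanesulfonimide) O=S(=O)(N(c1ccccc1)S(=O)(=O)C(F)(F)F)C(F)(F)F
Why: Kinetic enolisation of the methyl ketone at the methyl group (C7) and O-sulfonylation give the 1,1-disubstituted enol triflate, the lactone having no α-hydrogen and C5–H being the hindered site.

**Step 13**
Reactants: 20 C6 enol triflate
Product: 21 C9 primary alcohol
Conditions: HF·pyridine, pyridine, THF, 0 °C → rt
Reagents that add atoms: none
Why: Buffered acidic fluoride cleaves the silyl ether; basic Bu4NF is avoided because it can eliminate 1-substituted vinyl triflates to alkynes.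

**Step 14**
Reactants: 21 C9 primary alcohol
Product: 22 C9 aldehyde
Conditions: DMP (1,1,1-triacetoxy-1,1-dihydro-1,2-benziodoxol-3(1H)-one), NaHCO3, CH2Cl2, rt
Reagents that add atoms: none
Why: Buffered hypervalent-iodine oxidation of the primary alcohol to an aldehyde that has no α-hydrogen and cannot epimerise.

**Step 15**
Reactants: 22 C9 aldehyde; 23 ethyl vinyl ether
Product: 26 2-ethoxyallyl pivalate at C9 (both C9 epimers), via 1-ethoxyvinyllithium 24 (not isolated), via lithium C9 alkoxide 25 (not isolated)
Conditions: 23, t-BuLi, THF, −78 → 0 °C; 22, −78 °C; t-BuCOCl, DMAP (cat.), −78 °C → rt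
Reagents that add atoms: pivaloyl chloride CC(C)(C)C(Cl)=O
Why: 1,2-Addition of an α-alkoxyvinyllithium to the non-enolisable aldehyde, faster at −78 °C than attack on the hindered lactone or the triflate, followed by O-acylation of the alkoxide in the flask; the new C9 centre is later made planar, so both epimers serve.

**Step 16**
Reactants: 27 3-ethoxycyclopent-2-en-1-one
Product: 29 3-(tributylstannyl)cyclopent-2-en-1-one, via lithium stannyl carbinolate 28 (not isolated)
Conditions: Bu3SnH, LiN(i-Pr)2, THF, 0 °C; 27, −78 °C; then 1 M HCl, 0 °C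
Reagents that add atoms: tributyltin hydride CCCC[SnH](CCCC)CCCC; water O
Why: Addition of the stannyl anion to the carbonyl of the vinylogous ester and acid-induced 1,3-carbonyl transposition with loss of water and ethanol (as in the Stork–Danheiser sequence) give the β-stannyl enone; conjugate addition–elimination would give the same product because the ring is otherwise unsubstituted.

**Step 17**
Reactants: 26 2-ethoxyallyl pivalate with C6 enol triflate; 29 3-(tributylstannyl)cyclopent-2-en-1-one
Product: 30 dienone with ring D attached at C6 (C7=C6–C8=C15–C16=O)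
Conditions: Pd(PPh3)4 (cat.), CuCl, LiCl, DMSO, 50 °C
Reagents that add atoms: none
Why: Stille coupling with CuCl/LiCl acceleration for the hindered vinyl triflate and the electron-poor stannane; oxidative addition of the zerovalent palladium catalyst to the triflate should outrun ionisation of the neopentyl allylic pivalate.

**Step 18**
Reactants: 30 dienone with 2-ethoxyallyl pivalate
Product: 32 pentacyclic cycloadduct (C11 ketone, C15=C16 silyl enol ether, C6 exocyclic methylene), via 2-silyloxycyclopentadiene 31 (not isolated)
Conditions: LiN(SiMe3)2, THF, −78 °C; t-BuMe2SiOTf, −78 °C; then CH2Cl2, 2,6-di-tert-butyl-4-methylpyridine, Me3SiOTf, −78 → −40 °C; aq NaHCO3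
Reagents that add atoms: tert-butyldimethylsilyl trifluoromethanesulfonate CC(C)(C)[Si](C)(C)OS(=O)(=O)C(F)(F)F; water O
Why: Proposed new method: Me3SiOTf silylates the pivalate carbonyl and ionises C9 to a W-shaped 2-ethoxyallyl cation that is planar at C9 (so both C9 epimers converge), and this three-carbon 2π unit adds across C13 and C8 of the 2-silyloxycyclopentadiene in a (4+3) cycloaddition, most likely asynchronous (nucleophilic C13 onto C12, then the C9 enol ether onto C8 of the silyl oxocarbenium ion), after which the quench hydrolyses the C11 ethyl oxocarbenium ion to the ketone and leaves C16 as its silyl enol ether. The closest known reaction types are Lewis-acid-induced intramolecular (4+3) cycloadditions of 2-alkoxy- and 2-silyloxyallyl cations with tethered furans and butadienes and the intermolecular oxyallyl cation–cyclopentadiene route to bicyclo[3.2.1]oct-6-en-3-ones, whereas a tethered 2-silyloxycyclopentadiene as the 4π partner is without precedent. Ring B (C5, C6, C8, C9, C10) closes by 5-exo bonding of C9 to C8, and ring C (C8, C9, C11, C12, C13, C14) closes as the six-membered ring of the cycloadduct across the existing ring D, whose C14 becomes the one-carbon bridge. C9 is set by the extended (chair-like) approach of the W cation, the only one that holds the C9–C10 and C8–C6 bonds nearly eclipsed as the forming five-membered ring requires, and it puts C10 axial on ring C with H9 on the side of the C15–C16 bridge; C8 and C13 are set together by the diene face that is attacked, and the twist forced on ring B by the trans-diequatorial C10–C9 and C5–C6 bonds of the rigid lactone-bridged ring A places the silyloxy-bearing bridge on the face of H5, away from the C4 quaternary centre and its lactone. The step needs regioselectivity (C13 to C12 and C9 to C8, not to C7) and this facial selectivity: the silyloxy group makes C13 the nucleophilic terminus, closure onto C7 would be 5-endo, the lactone has no α-hydrogen, the low temperature holds back the 1,5-hydrogen shift of the diene, and C9 remains correctable by equilibration next to the C11 ketone.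

**Step 19**
Reactants: 32 pentacyclic cycloadduct
Product: 33 C11 alcohol (either epimer)
Conditions: NaBH4, MeOH/THF, 0 °C
Reagents that add atoms: none
Why: Hydride reduction of the only ketone; the hindered δ-lactone and the silyl enol ether should not react at 0 °C, and the carbinol configuration is of no consequence.

**Step 20**
Reactants: 33 C11 alcohol
Product: 34 C11 S-methyl xanthate
Conditions: KN(SiMe3)2, THF, −78 °C; CS2; MeI, −78 → 0 °C
Reagents that add atoms: carbon disulfide S=C=S; iodomethane CI
Why: Xanthate formation from the potassium alkoxide, the first half of the Barton–McCombie deoxygenation.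

**Step 21**
Reactants: 34 C11 xanthate
Product: 35 11-deoxy pentacycle (C15=C16 silyl enol ether, C6 exocyclic methylene)
Conditions: Bu3SnH, AIBN (cat.), toluene, 90 °C
Reagents that add atoms: none
Why: Barton–McCombie radical deoxygenation; the secondary C11 radical has only 4-exo or 5-endo paths to either alkene and should simply be reduced by the stannane.

**Step 22**
Reactants: 35 11-deoxy pentacycle
Product: 37 C7 primary alcohol (C6 epimers), via B-alkyl-9-BBN 36 (not isolated)
Conditions: 9-BBN, THF, rt → 45 °C; then 30% H2O2, aq NaOAc, 0 °C → rt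
Reagents that add atoms: 9-borabicyclo[3.3.1]nonane B1C2CCCC1CCC2 (boron of 36 only); hydrogen peroxide OO
Why: Hydroboration–oxidation in which the bulky borane should select the terminal methylene over the trisubstituted silyloxy alkene and place boron on C7; the C6 configuration formed here is not relied upon because it is equilibrated in step 24.

**Step 23**
Reactants: 37 C7 primary alcohol
Product: 38 C7 aldehyde (C6 epimers)
Conditions: DMP, pyridine, CH2Cl2, 0 °C → rt
Reagents that add atoms: none
Why: Buffered hypervalent-iodine oxidation of the primary alcohol, which should leave the silyl enol ether alone.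

**Step 24**
Reactants: 38 C7 aldehyde (C6 epimers)
Product: 39 6β-aldehyde (formyl group cis to H5 and trans to C4 on ring B)
Conditions: DBU (cat.), CH2Cl2, rt
Reagents that add atoms: none
Why: Base-mediated epimerisation through the enol under thermodynamic control, in which the formyl group should settle trans to the bulky C4 quaternary centre on the neighbouring C5, the configuration required at C6.

**Step 25**
Reactants: 39 6β-aldehyde
Product: 40 16-keto 7-aldehyde
Conditions: Bu4NF, AcOH, THF, 0 °C
Reagents that add atoms: none
Why: Buffered fluoride cleavage of the silyl enol ether to the C16 ketone; protonation occurs at C15 (a CH2) and C13 is a bridgehead, so no stereocentre is touched.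

**Step 26**
Reactants: 40 16-keto 7-aldehyde
Product: 41 17-nor-16-oxo C7 acid as the 2,3-acetonide
Conditions: NaClO2, NaH2PO4, 2-methyl-2-butene, t-BuOH/H2O, rt
Reagents that add atoms: sodium chlorite [Na+].[O-]Cl=O
Why: Pinnick oxidation of the aldehyde to the acid without epimerisation at C6; it is placed after the unmasking of C16 because a silyl enol ether would be chlorinated by the hypochlorous acid formed.

**Step 27**
Reactants: 41 17-nor-16-oxo C7 acid
Product: 42 2,3-acetonide of the target
Conditions: Ph3PCH3Br, KOt-Bu (excess ylide), THF, rt → 60 °C; then aq citric acid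
Reagents that add atoms: methyltriphenylphosphonium bromide C[P+](c1ccccc1)(c1ccccc1)c1ccccc1.[Br-]
Why: Wittig methylenation of the bicyclic C16 ketone (C17 introduced) with excess ylide, the first equivalent converting the acid into the inert carboxylate so that C6 and the lactone are not disturbed.

**Step 28**
Reactants: 42 2,3-acetonide of the target
Product: 43 target CNP0332607.1
Conditions: AcOH/H2O (4:1), 45 °C
Reagents that add atoms: none
Why: Acid-catalysed acetal hydrolysis under conditions mild enough to leave the exocyclic alkene, the lactone and the C6 centre unchanged.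

**Compound list**
1 | allyltrimethylsilane | C=CC[Si](C)(C)C | starting material
2 | [1-(trimethylsilyl)allyl]lithium | [Li]C(C=C)[Si](C)(C)C | intermediate
3 | (E)-1,3-bis(trimethylsilyl)propene | C[Si](C)(C)C/C=C/[Si](C)(C)C | intermediate
4 | 2,2-dimethyl-1,3-dioxan-5-one | CC1(C)OCC(=O)CO1 | starting material
5 | [(E)-1,3-bis(trimethylsilyl)allyl]lithium | [Li]C(/C=C/[Si](C)(C)C)[Si](C)(C)C | intermediate
6 | lithium 5-[(E)-1,3-bis(trimethylsilyl)allyl]-2,2-dimethyl-1,3-dioxan-5-olate | C[Si](C)(C)/C=C/C([Si](C)(C)C)C1([O-])COC(C)(C)OC1.[Li+] | intermediate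
7 | 2,2-dimethyl-5-[(E)-3-(trimethylsilyl)prop-2-en-1-ylidene]-1,3-dioxane | C[Si](C)(C)/C=C/C=C1COC(C)(C)OC1 | intermediate
8 | 2-[(E)-3-(trimethylsilyl)prop-2-en-1-ylidene]propane-1,3-diol | OCC(CO)=C/C=C/[Si](C)(C)C | intermediate
9 | citraconic anhydride | CC1=CC(=O)OC1=O | starting material
10 | citraconate half-ester of 8 (ester at the carbonyl remote from the methyl group; either arm acylated) | OCC(COC(=O)/C=C(/C)C(=O)O)=C/C=C/[Si](C)(C)C | intermediate
11 | racemic Diels–Alder acid (relative configuration shown; C3 silyl centre undefined) | OC[C@@]12COC(=O)[C@@H]1[C@](C)(C(=O)O)C([Si](C)(C)C)C=C2 | intermediate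
12 | Diels–Alder acid, single enantiomer: ring A 1-ene, cis-fused γ-lactone C6(=O)–O–C20, C19 acid and C18 methyl on C4, C9 hydroxymethyl on C10, SiMe3 on C3 | OC[C@@]12COC(=O)[C@@H]1[C@](C)(C(=O)O)C([Si](C)(C)C)C=C2 | intermediate
13 | C19 methyl ester of 12 | OC[C@@]12COC(=O)[C@@H]1[C@](C)(C(=O)OC)C([Si](C)(C)C)C=C2 | intermediate
14 | desilylated 2,3-ene hydroxy ester with γ-lactone | OC[C@@]12COC(=O)[C@@H]1[C@](C)(C(=O)OC)C=CC2 | intermediate
15 | C9 tert-butyldimethylsilyl ether of 14 | CC(C)(C)[Si](C)(C)OC[C@@]12COC(=O)[C@@H]1[C@](C)(C(=O)OC)C=CC2 | intermediate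
16 | lithium C20 alkoxide of the ring-opened C6 methyl ketone C19 methyl ester | CC(C)(C)[Si](C)(C)OC[C@]1(C[O-])CC=C[C@@](C)(C(=O)OC)[C@H]1C(C)=O.[Li+] | intermediate
17 | 19,20-δ-lactone with C6 acetyl group, 2,3-ene and C9 silyl ether | CC(C)(C)[Si](C)(C)OC[C@]12COC(=O)[C@](C)(C=CC1)[C@H]2C(C)=O | intermediate
18 | 2,3-cis-diol of 17 (hydroxyls anti to the lactone bridge) | CC(C)(C)[Si](C)(C)OC[C@]12COC(=O)[C@](C)([C@@H](O)[C@@H](O)C1)[C@H]2C(C)=O | intermediate
19 | 2,3-acetonide methyl ketone | CC(C)(C)[Si](C)(C)OC[C@]12COC(=O)[C@](C)([C@@H](OC3(C)C)[C@@H](O3)C1)[C@H]2C(C)=O | intermediate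
20 | 2,3-acetonide C6 enol triflate with C9 silyl ether | CC(C)(C)[Si](C)(C)OC[C@]12COC(=O)[C@](C)([C@@H](OC3(C)C)[C@@H](O3)C1)[C@H]2C(=C)OS(=O)(=O)C(F)(F)F | intermediate
21 | C9 alcohol enol triflate | OC[C@]12COC(=O)[C@](C)([C@@H](OC3(C)C)[C@@H](O3)C1)[C@H]2C(=C)OS(=O)(=O)C(F)(F)F | intermediate
22 | C9 aldehyde enol triflate | O=C[C@]12COC(=O)[C@](C)([C@@H](OC3(C)C)[C@@H](O3)C1)[C@H]2C(=C)OS(=O)(=O)C(F)(F)F | intermediate
23 | ethyl vinyl ether | C=COCC | starting material
24 | 1-ethoxyvinyllithium | [Li]C(=C)OCC | intermediate
25 | lithium C9 alkoxide of the 1-ethoxyvinyl adduct (both C9 epimers) | [Li+].[O-]C(C(=C)OCC)[C@]12COC(=O)[C@](C)([C@@H](OC3(C)C)[C@@H](O3)C1)[C@H]2C(=C)OS(=O)(=O)C(F)(F)F | intermediate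
26 | 2-ethoxyallyl pivalate at C9 beside the C6 enol triflate (both C9 epimers) | C=C(OCC)C(OC(=O)C(C)(C)C)[C@]12COC(=O)[C@](C)([C@@H](OC3(C)C)[C@@H](O3)C1)[C@H]2C(=C)OS(=O)(=O)C(F)(F)F | intermediate
27 | 3-ethoxycyclopent-2-en-1-one | CCOC1=CC(=O)CC1 | starting material
28 | lithium 3-ethoxy-1-(tributylstannyl)cyclopent-2-en-1-olate | CCCC[Sn](CCCC)(CCCC)C1([O-])C=C(OCC)CC1.[Li+] | intermediate
29 | 3-(tributylstannyl)cyclopent-2-en-1-one | CCCC[Sn](CCCC)(CCCC)C1=CC(=O)CC1 | intermediate
30 | dienone: 3-oxocyclopent-1-enyl (ring D) on C6 of the C6=C7 methylene, 2-ethoxyallyl pivalate at C9 | C=C(OCC)C(OC(=O)C(C)(C)C)[C@]12COC(=O)[C@](C)([C@@H](OC3(C)C)[C@@H](O3)C1)[C@H]2C(=C)C4=CC(=O)CC4 | intermediate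
31 | 2-silyloxycyclopentadiene (C8=C15–C16(OSi)=C13) tethered to the 2-ethoxyallyl pivalate | C=C(OCC)C(OC(=O)C(C)(C)C)[C@]12COC(=O)[C@](C)([C@@H](OC3(C)C)[C@@H](O3)C1)[C@H]2C(=C)C4=CC(O[Si](C)(C)C(C)(C)C)=CC4 | intermediate
32 | pentacyclic cycloadduct: C11 ketone, C15=C16 silyl enol ether, C6 exocyclic methylene, 2,3-acetonide, 19,20-lactone | CC(C)(C)[Si](C)(C)OC1=C[C@]23C[C@H]1CC(=O)[C@H]2[C@]12COC(=O)[C@](C)([C@@H](OC4(C)C)[C@@H](O4)C1)[C@H]2C3=C | intermediate
33 | C11 alcohol of 32 | CC(C)(C)[Si](C)(C)OC1=C[C@]23C[C@H]1CC(O)[C@H]2[C@]12COC(=O)[C@](C)([C@@H](OC4(C)C)[C@@H](O4)C1)[C@H]2C3=C | intermediate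
34 | C11 S-methyl xanthate | CC(C)(C)[Si](C)(C)OC1=C[C@]23C[C@H]1CC(OC(=S)SC)[C@H]2[C@]12COC(=O)[C@](C)([C@@H](OC4(C)C)[C@@H](O4)C1)[C@H]2C3=C | intermediate
35 | 11-deoxy pentacycle with C15=C16 silyl enol ether and C6 methylene | CC(C)(C)[Si](C)(C)OC1=C[C@]23C[C@H]1CC[C@H]2[C@]12COC(=O)[C@](C)([C@@H](OC4(C)C)[C@@H](O4)C1)[C@H]2C3=C | intermediate
36 | B-(C7-alkyl)-9-borabicyclo[3.3.1]nonane adduct of 35 | CC(C)(C)[Si](C)(C)OC1=C[C@]23C[C@H]1CC[C@H]2[C@]12COC(=O)[C@](C)([C@@H](OC4(C)C)[C@@H](O4)C1)[C@H]2C3CB5C6CCCC5CCC6 | intermediate
37 | C7 primary alcohol (C6 epimers) | CC(C)(C)[Si](C)(C)OC1=C[C@]23C[C@H]1CC[C@H]2[C@]12COC(=O)[C@](C)([C@@H](OC4(C)C)[C@@H](O4)C1)[C@H]2C3CO | intermediate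
38 | C7 aldehyde (C6 epimers) | CC(C)(C)[Si](C)(C)OC1=C[C@]23C[C@H]1CC[C@H]2[C@]12COC(=O)[C@](C)([C@@H](OC4(C)C)[C@@H](O4)C1)[C@H]2C3C=O | intermediate
39 | 6β-aldehyde with C15=C16 silyl enol ether | CC(C)(C)[Si](C)(C)OC1=C[C@]23C[C@H]1CC[C@H]2[C@]12COC(=O)[C@](C)([C@@H](OC4(C)C)[C@@H](O4)C1)[C@H]2[C@@H]3C=O | intermediate
40 | 16-keto 7-aldehyde | O=C1C[C@]23C[C@H]1CC[C@H]2[C@]12COC(=O)[C@](C)([C@@H](OC4(C)C)[C@@H](O4)C1)[C@H]2[C@@H]3C=O | intermediate
41 | 17-nor-16-oxo C7 acid, 2,3-acetonide | O=C1C[C@]23C[C@H]1CC[C@H]2[C@]12COC(=O)[C@](C)([C@@H](OC4(C)C)[C@@H](O4)C1)[C@H]2[C@@H]3C(=O)O | intermediate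
42 | 2,3-acetonide of the target | C=C1C[C@]23C[C@H]1CC[C@H]2[C@]12COC(=O)[C@](C)([C@@H](OC4(C)C)[C@@H](O4)C1)[C@H]2[C@@H]3C(=O)O | intermediate
43 | CNP0332607.1 | C=C1C[C@]23C[C@H]1CC[C@H]2[C@]12COC(=O)[C@](C)([C@@H](O)[C@@H](O)C1)[C@H]2[C@@H]3C(=O)O | target

**Step count and risks**
Total step count: 28. Longest linear sequence: 27 steps (steps 1–15 and 17–28; step 16 is the one-step side branch).

Steps most likely to fail:

1. Step 18 (proposed new method). The hindered pivalate may ionise too slowly, the enol ether may be protonated, the silyloxydiene may isomerise by 1,5-hydrogen shift before it is trapped, a 1,2-shift from C10 may intercept the cation, or the cation may add to the wrong diene face or in the compact mode. Fallback with known reactions, closing ring B and ring C one after the other: it sets out from aldehyde 22. A Wittig reaction with (formylmethylene)triphenylphosphorane (toluene, 80 °C) should give the (E)-enal F1. Stille coupling with 29 under the conditions of step 17 should give the enal–dienone F2. A reductive β,β'-cyclisation (Bu3SnH, AIBN, benzene, 80 °C, or SmI2, t-BuOH, THF, −78 °C) follows, in which the O-metallated allylic radical centred on C9 attacks C8 of the dienone in a 5-exo mode; it should give the tetracyclic keto aldehyde F3 with ring B closed. Selective reduction of the aldehyde (NaBH4, MeOH/CH2Cl2, −78 °C) should give the primary alcohol F4, and an Appel-type iodination (I2, PPh3, imidazole) the iodide F5. Kinetic enolisation of the cyclopentanone towards C13 (LiN(i-Pr)2, THF, −78 °C → rt; C15 is shielded by the quaternary C8) and intramolecular alkylation at C12 should then give the pentacyclic 16-ketone F6 with ring C closed. Silylation of F6 (t-BuMe2SiOTf, Et3N, CH2Cl2; enolisation is possible only towards C15 because C13 is a bridgehead) comes back to the route at 35, which makes steps 19–21 unnecessary. The C8/C9 configuration would then be set kinetically in the radical closure, under the same ring B twist bias.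

2. Step 4. The ester-tethered cycloaddition may be too slow (substituent cis on the diene terminus, trisubstituted dienophile, unfavourable ester conformer), so that polymerisation, double-bond isomerisation of the half-ester or acylation at the wrong anhydride carbonyl takes over. Fallback without the tether: it sets out from acetonide 7 and anhydride 9. A bimolecular Diels–Alder reaction (toluene, BHT, 110–140 °C, or high pressure) should pair C10 with C5 and C3 with C4, the only orientation that avoids two adjacent quaternary carbons, and give the spiro anhydride F7, in which C10 is not yet a stereocentre. Aqueous acid (AcOH/H2O/THF, 40 °C) then removes the acetonide, and the hydroxymethyl arm cis to the anhydride should close the five-membered lactone at C6 and free the C19 acid, which comes back to the route at the racemic acid 11.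

3. Step 9. MeLi may enolise the lactone at C5, add twice, or attack the methyl ester, and the translactonisation may stop at the lactol. Fallback by amide activation: it sets out from 15. Aminolysis of the γ-lactone with MeNHOMe·HCl and i-PrMgCl (THF, −20 → 0 °C) should open it to the N-methoxy-N-methylamide, and the released C20 alkoxide, 1,3-diaxial to the C19 ester, should lactonise in the same flask to the δ-lactone Weinreb amide F8. MeMgBr (THF, 0 °C) then stops at the ketone through the chelated adduct (Weinreb ketone synthesis) and comes back to the route at 17.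

**Further compounds**
F1 | step 18 | (E)-enal from 22 (C9=C11–C12 aldehyde) with C6 enol triflate | O=C/C=C/[C@]12COC(=O)[C@](C)([C@@H](OC3(C)C)[C@@H](O3)C1)[C@H]2C(=C)OS(=O)(=O)C(F)(F)F
F2 | step 18 | enal–dienone (ring D enone on C6) | O=C/C=C/[C@]12COC(=O)[C@](C)([C@@H](OC3(C)C)[C@@H](O3)C1)[C@H]2C(=C)C4=CC(=O)CC4
F3 | step 18 | tetracyclic keto aldehyde (ring B closed, C12 aldehyde, C16 ketone) | O=CC[C@H]4[C@]12COC(=O)[C@](C)([C@@H](OC3(C)C)[C@@H](O3)C1)[C@H]2C(=C)[C@]45CC(=O)CC5
F4 | step 18 | C12 primary alcohol | OCC[C@H]4[C@]12COC(=O)[C@](C)([C@@H](OC3(C)C)[C@@H](O3)C1)[C@H]2C(=C)[C@]45CC(=O)CC5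
F5 | step 18 | C12 iodide | ICC[C@H]4[C@]12COC(=O)[C@](C)([C@@H](OC3(C)C)[C@@H](O3)C1)[C@H]2C(=C)[C@]45CC(=O)CC5
F6 | step 18 | pentacyclic 16-ketone with C6 methylene (desilylated 35) | O=C1C[C@]23C[C@H]1CC[C@H]2[C@]12COC(=O)[C@](C)([C@@H](OC4(C)C)[C@@H](O4)C1)[C@H]2C3=C
F7 | step 4 | spiro anhydride from 7 and 9 (racemic, relative configuration shown, C3 undefined) | CC1(C)OCC2(CO1)C=CC([Si](C)(C)C)[C@@]3(C)C(=O)OC(=O)[C@@H]23
F8 | step 9 | 19,20-δ-lactone with C6 N-methoxy-N-methylamide | CC(C)(C)[Si](C)(C)OC[C@]12COC(=O)[C@](C)(C=CC1)[C@H]2C(=O)N(C)OC
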